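**Retrosynthetic overview**
1. Target 24 ⇒ Suzuki–Miyaura union of alkenyl boronate 20 with alkenyl iodide 23; 20 ⇒ cross-metathesis of the 2-methylallyl dioxane 18 with vinyl boronate 19.
2. 18 ⇒ tertiary hydroperoxide 15 + methyl propiolate 16: the only ring of the target, the 1,2-dioxane, is closed last through the C-3–C-4 bond, by 6-exo addition of a C-4 radical to a β-peroxyacrylate made in the same flask.
3. Feature used: C-3 bears both ring oxygen O-2 and the CH2CO2Me arm, so O-2–C-3–CH2–CO2Me is the reduced form of a peroxy-substituted acrylate with C-3 as β-carbon; C-4 (H, CH3) is a secondary radical site; the O-1–O-2 bond is the two-atom tether that makes the closure six-membered.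
4. 15 ⇒ oxetane 11 (perhydrolysis at the quaternary carbon with inversion) ⇒ 1,3-diol 9 ⇒ (S)-2-methylglycidol 1 by two copper-catalysed Grignard openings.
5. Ring order: the oxiranes (1, 5) and the oxetane (11) are temporary carriers of the quaternary C–O centre; the 1,2-dioxane is formed in step 11 and kept to the end.

Key step: step 11

Assumption: 9–15 and 17 are carried as mixtures of epimers at the carbinol/iodide carbon, because that centre becomes the planar radical of step 11; 1, 2, 6, 16, 19 and 21 are taken as commercial.

**Step 1**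
Reactants: 1 [(2S)-2-methyloxiran-2-yl]methanol; 2 prop-1-en-2-ylmagnesium bromide
Product: 3 (2R)-2,4-dimethylpent-4-ene-1,2-diol
Conditions: 2 (2.5 equiv), CuBr·SMe2 (10 mol%), THF, −40 → 0 °C; aq. NH4Cl
Reagents that add atoms: none
Why: Copper-catalysed Grignard opening of the 2,2-disubstituted epoxide (SN2) occurs at the unhindered CH2 terminus, so the quaternary stereocentre of 1 is not touched.

**Step 2**
Reactants: 3 (2R)-2,4-dimethylpent-4-ene-1,2-diol
Product: 5 (2R)-2-methyl-2-(2-methylprop-2-en-1-yl)oxirane, via primary tosylate 4 (not isolated)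
Conditions: NaH (2.2 equiv), THF, 0 °C; then 1-(p-toluenesulfonyl)imidazole, 0 °C → rt
Reagents that add atoms: none
Why: Selective sulfonylation of the primary hydroxyl and intramolecular Williamson closure (3-exo-tet) by the tertiary alkoxide form the epoxide with the C–O bond of the stereocentre retained.

**Step 3**
Reactants: 5 (2R)-2-methyl-2-(2-methylprop-2-en-1-yl)oxirane; 6 ethenylmagnesium bromide
Product: 7 (4S)-2,4-dimethylhepta-1,6-dien-4-ol
Conditions: 6 (1.5 equiv), CuBr·SMe2 (10 mol%), THF, −40 → 0 °C; aq. NH4Cl
Reagents that add atoms: none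
Why: The same copper-catalysed SN2 opening at the epoxide CH2 installs the allyl arm without involving the stereocentre (the descriptor changes only through the priority order).

**Step 4**
Reactants: 7 (4S)-2,4-dimethylhepta-1,6-dien-4-ol
Product: 8 (4R)-4-hydroxy-4,6-dimethylhept-6-en-2-one
Conditions: PdCl2 (10 mol%), CuCl (1 equiv), O2 (1 atm), DMF/H2O (7:1), rt
Reagents that add atoms: water O
Why: Wacker–Tsuji oxidation converts the monosubstituted alkene into the methyl ketone in the Markovnikov sense, while the 1,1-disubstituted alkene is inert under these conditions.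

**Step 5**
Reactants: 8 (4R)-4-hydroxy-4,6-dimethylhept-6-en-2-one
Product: 9 (4R)-4,6-dimethylhept-6-ene-2,4-diol (both C-2 epimers)
Conditions: NaBH4, MeOH, 0 °C
Reagents that add atoms: none
Why: Borohydride reduction of the ketone; the new carbinol centre is deliberately left uncontrolled because it is erased in step 11.

**Step 6**
Reactants: 9 (4R)-4,6-dimethylhept-6-ene-2,4-diol
Product: 11 (2R)-2,4-dimethyl-2-(2-methylprop-2-en-1-yl)oxetane (both C-4 epimers), via secondary tosylate 10 (not isolated)
Conditions: TsCl (1.05 equiv), pyridine, 0 °C; then KOt-Bu (2.2 equiv), THF, 0 °C → rt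
Reagents that add atoms: none
Why: Only the secondary hydroxyl is sulfonylated, and the tertiary alkoxide then closes the oxetane by intramolecular Williamson etherification (4-exo-tet), which retains the tertiary C–O bond and its configuration.

**Step 7**
Reactants: 11 (2R)-2,4-dimethyl-2-(2-methylprop-2-en-1-yl)oxetane
Product: 12 (4S)-4-hydroperoxy-4,6-dimethylhept-6-en-2-ol
Conditions: H2O2 (anhydrous, in Et2O, 10 equiv), TMSOTf (0.1 equiv), Et2O, −78 → −40 °C
Reagents that add atoms: hydrogen peroxide OO
Why: Lewis-acid-promoted perhydrolysis of a 2,2-disubstituted oxetane occurs at the more substituted carbon with inversion, which sets the configuration of the tertiary hydroperoxide and returns the secondary alcohol.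

**Step 8**
Reactants: 12 (4S)-4-hydroperoxy-4,6-dimethylhept-6-en-2-ol
Product: 13 (4S)-4-[(2-methoxypropan-2-yl)peroxy]-4,6-dimethylhept-6-en-2-ol
Conditions: 2-methoxypropene (1.2 equiv), PPTS (5 mol%), CH2Cl2, −20 °C
Reagents that add atoms: 2-methoxypropene COC(C)=C
Why: Acid-catalysed addition of a hydroperoxide to an enol ether (peroxyketal protection) should occur at the more nucleophilic OOH before the hindered secondary hydroxyl.

**Step 9**
Reactants: 13 (4S)-4-[(2-methoxypropan-2-yl)peroxy]-4,6-dimethylhept-6-en-2-ol
Product: 14 (4S)-6-iodo-4-[(2-methoxypropan-2-yl)peroxy]-2,4-dimethylhept-1-ene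
Conditions: PPh3, I2, imidazole, CH2Cl2, 0 °C
Reagents that add atoms: iodine II
Why: Appel iodination of the secondary alcohol (SN2); the phosphine is held as its iodine adduct, so the peroxyketal should not be reduced.

**Step 10**
Reactants: 14 (4S)-6-iodo-4-[(2-methoxypropan-2-yl)peroxy]-2,4-dimethylhept-1-ene
Product: 15 (4S)-4-hydroperoxy-6-iodo-2,4-dimethylhept-1-ene
Conditions: PPTS (10 mol%), MeOH, 0 °C; used at once
Reagents that add atoms: none
Why: Acid-catalysed transketalisation with methanol releases the hydroperoxide under conditions that leave the secondary iodide and the alkene alone.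

**Step 11**
Reactants: 15 (4S)-4-hydroperoxy-6-iodo-2,4-dimethylhept-1-ene; 16 methyl prop-2-ynoate
Product: 18 methyl 2-[(3S,4R,6R)-4,6-dimethyl-6-(2-methylprop-2-en-1-yl)-1,2-dioxan-3-yl]acetate, via peroxyacrylate 17 (not isolated)
Conditions: 16 (1.05 equiv), N-methylmorpholine (10 mol%), toluene, 0 °C; then (Me3Si)3SiH (1.5 equiv), Et3B (0.3 equiv), air, toluene (0.01 M), −20 °C
Reagents that add atoms: none
Why: Proposed new method: the hydroperoxide first adds to methyl propiolate under tertiary-amine catalysis to give the (E)-β-peroxyacrylate 17, then iodine abstraction by the silyl radical generates the secondary C-4 radical, which adds to the peroxide-bearing acrylate β-carbon, and the resulting α-ester radical takes hydrogen from the silane to carry the chain. The closest known reaction types are the amine-catalysed oxa-Michael addition of alcohols to propiolates and the 6-exo radical cyclisation of β-alkoxyacrylates that gives 2,3-trans-tetrahydropyrans; only the O–O tether is new. The 1,2-dioxane closes in the 6-exo-trig mode through the new C-3–C-4 bond. C-3 and C-4 are set together in a chair transition state in which the radical methyl group and the E-acrylate terminus are both pseudo-equatorial (3,4-trans), and their sense relative to the fixed C-6 centre follows from the 2-methylallyl arm lying equatorial and the smaller C-6 methyl axial, which places the new C-4 methyl cis to that arm. The step needs ring closure to beat simple reduction of the radical, attack on the 1,1-disubstituted alkene, displacement of iodide by the hydroperoxide and O–O homolysis of the vinylogous perester; this is served by the polarity match between the nucleophilic alkyl radical and the acrylate, by a low stationary silane concentration, by the weak amine base and by forming 17 cold and consuming it at −20 °C without isolation. Hydrogen transfer to the β-peroxy α-ester radical must also outrun its collapse to an epoxide, which the ester-stabilised radical and the good hydrogen donor should allow.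

**Step 12**
Reactants: 18 methyl 2-[(3S,4R,6R)-4,6-dimethyl-6-(2-methylprop-2-en-1-yl)-1,2-dioxan-3-yl]acetate; 19 2-ethenyl-4,4,5,5-tetramethyl-1,3,2-dioxaborolane
Product: 20 methyl 2-[(3S,4R,6R)-4,6-dimethyl-6-[(2E)-2-methyl-3-(4,4,5,5-tetramethyl-1,3,2-dioxaborolan-2-yl)prop-2-en-1-yl]-1,2-dioxan-3-yl]acetate
Conditions: 19 (5 equiv), second-generation Hoveyda–Grubbs catalyst (10 mol%), CH2Cl2, 40 °C
Reagents that add atoms: none
Why: Cross-metathesis of a 1,1-disubstituted alkene with a vinyl boronate should give the trisubstituted alkenyl boronate as the thermodynamically favoured E isomer, and dialkyl peroxides and esters are tolerated by ruthenium carbenes.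

**Step 13**
Reactants: 21 prop-2-yn-1-ylbenzene
Product: 23 [(2E)-3-iodoprop-2-en-1-yl]benzene, via alkenylzirconocene chloride 22 (not isolated)
Conditions: Cp2Zr(H)Cl (1.2 equiv), THF, rt; then I2, 0 °C
Reagents that add atoms: iodine II
Why: Hydrozirconation of the terminal alkyne is syn and places zirconium at the terminus, and iodinolysis proceeds with retention, so the E-alkenyl iodide should result.

**Step 14**
Reactants: 20 methyl 2-[(3S,4R,6R)-4,6-dimethyl-6-[(2E)-2-methyl-3-(4,4,5,5-tetramethyl-1,3,2-dioxaborolan-2-yl)prop-2-en-1-yl]-1,2-dioxan-3-yl]acetate; 23 [(2E)-3-iodoprop-2-en-1-yl]benzene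
Product: 24 methyl 2-[(3S,4R,6R)-4,6-dimethyl-6-[(2E,4E)-2-methyl-6-phenylhexa-2,4-dien-1-yl]-1,2-dioxan-3-yl]acetate
Conditions: Pd(dppf)Cl2 (5 mol%), K3PO4 (3 equiv), THF/H2O (10:1), rt, degassed
Reagents that add atoms: none
Why: Suzuki–Miyaura coupling joins the two alkenyl partners with retention of both double-bond geometries at room temperature, mild enough for the hindered dialkyl peroxide and for the base-sensitive skipped benzyl–diene unit.

**Compound list**
1 | [(2S)-2-methyloxiran-2-yl]methanol | C[C@]1(CO)CO1 | starting material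
2 | prop-1-en-2-ylmagnesium bromide | C=C(C)[Mg]Br | starting material
3 | (2R)-2,4-dimethylpent-4-ene-1,2-diol | O[C@](C)(CC(C)=C)CO | intermediate
4 | (2R)-2-hydroxy-2,4-dimethylpent-4-en-1-yl 4-methylbenzenesulfonate | O[C@](C)(CC(C)=C)COS(=O)(=O)c1ccc(C)cc1 | intermediate
5 | (2R)-2-methyl-2-(2-methylprop-2-en-1-yl)oxirane | O1[C@](C)(CC(C)=C)C1 | intermediate
6 | ethenylmagnesium bromide | C=C[Mg]Br | starting material
7 | (4S)-2,4-dimethylhepta-1,6-dien-4-ol | O[C@](C)(CC(C)=C)CC=C | intermediate
8 | (4R)-4-hydroxy-4,6-dimethylhept-6-en-2-one | O[C@](C)(CC(C)=C)CC(C)=O | intermediate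
9 | (4R)-4,6-dimethylhept-6-ene-2,4-diol (C-2 epimers) | O[C@](C)(CC(C)=C)CC(C)O | intermediate
10 | (4R)-4-hydroxy-4,6-dimethylhept-6-en-2-yl 4-methylbenzenesulfonate (C-2 epimers) | O[C@](C)(CC(C)=C)CC(C)OS(=O)(=O)c1ccc(C)cc1 | intermediate
11 | (2R)-2,4-dimethyl-2-(2-methylprop-2-en-1-yl)oxetane (C-4 epimers) | O1[C@](C)(CC(C)=C)CC1C | intermediate
12 | (4S)-4-hydroperoxy-4,6-dimethylhept-6-en-2-ol (C-2 epimers) | OO[C@@](C)(CC(C)=C)CC(C)O | intermediate
13 | (4S)-4-[(2-methoxypropan-2-yl)peroxy]-4,6-dimethylhept-6-en-2-ol (C-2 epimers) | COC(C)(C)OO[C@@](C)(CC(C)=C)CC(C)O | intermediate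
14 | (4S)-6-iodo-4-[(2-methoxypropan-2-yl)peroxy]-2,4-dimethylhept-1-ene (C-6 epimers) | COC(C)(C)OO[C@@](C)(CC(C)=C)CC(C)I | intermediate
15 | (4S)-4-hydroperoxy-6-iodo-2,4-dimethylhept-1-ene (C-6 epimers) | OO[C@@](C)(CC(C)=C)CC(C)I | intermediate
16 | methyl prop-2-ynoate | COC(=O)C#C | starting material
17 | methyl (2E)-3-{[(4S)-6-iodo-2,4-dimethylhept-1-en-4-yl]peroxy}prop-2-enoate | COC(=O)/C=C/OO[C@@](C)(CC(C)=C)CC(C)I | intermediate
18 | methyl 2-[(3S,4R,6R)-4,6-dimethyl-6-(2-methylprop-2-en-1-yl)-1,2-dioxan-3-yl]acetate | COC(=O)C[C@@H]1OO[C@@](C)(CC(C)=C)C[C@H]1C | intermediate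
19 | 2-ethenyl-4,4,5,5-tetramethyl-1,3,2-dioxaborolane | C=CB1OC(C)(C)C(C)(C)O1 | starting material
20 | methyl 2-[(3S,4R,6R)-4,6-dimethyl-6-[(2E)-2-methyl-3-(4,4,5,5-tetramethyl-1,3,2-dioxaborolan-2-yl)prop-2-en-1-yl]-1,2-dioxan-3-yl]acetate | COC(=O)C[C@@H]1OO[C@@](C)(C/C(C)=C/B2OC(C)(C)C(C)(C)O2)C[C@H]1C | intermediate
21 | prop-2-yn-1-ylbenzene | C#CCc1ccccc1 | starting material
22 | chlorobis(cyclopentadienyl)[(1E)-3-phenylprop-1-en-1-yl]zirconium | Cl[Zr](/C=C/Cc1ccccc1)(C1C=CC=C1)C1C=CC=C1 | intermediate
23 | [(2E)-3-iodoprop-2-en-1-yl]benzene | I/C=C/Cc1ccccc1 | intermediate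
24 | methyl 2-[(3S,4R,6R)-4,6-dimethyl-6-[(2E,4E)-2-methyl-6-phenylhexa-2,4-dien-1-yl]-1,2-dioxan-3-yl]acetate | COC(=O)C[C@@H]1OO[C@@](C)(C/C(C)=C/C=C/Cc2ccccc2)C[C@H]1C | target

**Step count**
Total steps: 14. Longest linear sequence: 13 (steps 1–12 and 14; step 13 makes the coupling partner).

**Steps most likely to fail**

1. Step 11 (proposed new method). What may go wrong:
   - cleavage of the weak O–O bond of the vinylogous perester 17, thermally or by silyl radicals, before the ring closes;
   - too little discrimination between methyl and 2-methylallyl on C-6 in the chair, so that the (3R,4S,6R) isomer forms alongside 18;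
   - displacement of iodide by the hydroperoxide to give a dioxolane;
   - collapse of the β-peroxy radical to an epoxide.

   Fallback with known chemistry, setting out from 14 and returning at 18; the ring is then closed through O-2–C-3 instead. Hydrostannation of 16 (Bu3SnH, AIBN) gives methyl (2E)-3-(tributylstannyl)prop-2-enoate F1. Radical alkenylation of iodide 14 with F1 (Et3B, air, benzene, rt) proceeds by addition of the alkyl radical to the tin-bearing carbon and loss of the stannyl radical, which abstracts iodine from 14. It should give methyl (2E,6R)-6-[(2-methoxypropan-2-yl)peroxy]-4,6,8-trimethylnona-2,8-dienoate F2 as C-4 epimers. PPTS in methanol frees methyl (2E,6R)-6-hydroperoxy-4,6,8-trimethylnona-2,8-dienoate F3. Diethylamine in trifluoroethanol then effects the 6-exo oxa-Michael closure established for 1,2-dioxane-3-acetates. This fallback has no control at C-4, so 18 would have to be separated by chromatography from the isomers epimeric at C-4 and C-3.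

2. Step 12. What may go wrong: non-productive metathesis, because the ruthenium carbene fails to engage the 1,1-disubstituted alkene next to the quaternary C-6, or the boron-substituted carbene is consumed by self-metathesis of 19; incomplete E control is also possible.

   Fallback, setting out from 18 and returning at 24 without boron or palladium. Cross-metathesis with the electron-poor partner (E)-but-2-enal (same catalyst) should give methyl 2-[(3S,4R,6R)-4,6-dimethyl-6-[(2E)-2-methyl-4-oxobut-2-en-1-yl]-1,2-dioxan-3-yl]acetate F4. Separately, (2-bromoethyl)benzene and 1-phenyl-1H-tetrazole-5-thiol (K2CO3, acetone) give 1-phenyl-5-[(2-phenylethyl)sulfanyl]-1H-tetrazole F5, which is oxidised (H2O2, (NH4)6Mo7O24, EtOH) to 1-phenyl-5-[(2-phenylethyl)sulfonyl]-1H-tetrazole F6. Julia–Kocienski olefination of F4 with F6 (KHMDS, DME, −60 °C, base added to the mixture of both) should give 24 with the new disubstituted alkene E.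

3. Step 7. What may go wrong: ionisation of the activated oxetane at the tertiary carbon (SN1 leakage, assisted by the neighbouring 1,1-disubstituted alkene) with partial loss of configuration. This would be hidden in the C-2 epimer mixture of 12 and would become an enantiomeric impurity after step 11.

   Fallback, setting out from 8 and returning at 12. Evans–Saksena reduction of 8 (Me4NBH(OAc)3, MeCN/AcOH, −30 °C) should give the anti diol (2R,4R)-4,6-dimethylhept-6-ene-2,4-diol F7. Tosylation and closure as in step 6 (inversion at the secondary carbon) give (2R,4S)-2,4-dimethyl-2-(2-methylprop-2-en-1-yl)oxetane F8. Perhydrolysis as in step 7 gives the (2S,4S) epimer of 12. Any product of stereochemical leakage at the tertiary centre is now a diastereomer and is removed by chromatography before the material re-enters the route at 12.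

**Further compounds**
F1 | step 11 | methyl (2E)-3-(tributylstannyl)prop-2-enoate | CCCC[Sn](CCCC)(CCCC)/C=C/C(=O)OC
F2 | step 11 | methyl (2E,6R)-6-[(2-methoxypropan-2-yl)peroxy]-4,6,8-trimethylnona-2,8-dienoate | COC(=O)/C=C/C(C)C[C@](C)(CC(C)=C)OOC(C)(C)OC
F3 | step 11 | methyl (2E,6R)-6-hydroperoxy-4,6,8-trimethylnona-2,8-dienoate | COC(=O)/C=C/C(C)C[C@](C)(CC(C)=C)OO
F4 | step 12 | methyl 2-[(3S,4R,6R)-4,6-dimethyl-6-[(2E)-2-methyl-4-oxobut-2-en-1-yl]-1,2-dioxan-3-yl]acetate | COC(=O)C[C@@H]1OO[C@@](C)(C/C(C)=C/C=O)C[C@H]1C
F5 | step 12 | 1-phenyl-5-[(2-phenylethyl)sulfanyl]-1H-tetrazole | C(Cc1ccccc1)Sc1nnnn1-c1ccccc1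
F6 | step 12 | 1-phenyl-5-[(2-phenylethyl)sulfonyl]-1H-tetrazole | O=S(=O)(CCc1ccccc1)c1nnnn1-c1ccccc1
F7 | step 7 | (2R,4R)-4,6-dimethylhept-6-ene-2,4-diol | O[C@](C)(CC(C)=C)C[C@@H](C)O
F8 | step 7 | (2R,4S)-2,4-dimethyl-2-(2-methylprop-2-en-1-yl)oxetane | O1[C@](C)(CC(C)=C)C[C@@H]1C
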